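**Retrosynthetic overview**
1. The target is unmasked at the end from a fully assembled enoate / aryl pivalate / bis-alkoxyamine by one N–O reduction and one global hydride reduction.
2. Each 2,3-trans dihydrobenzofuran is cut at two bonds: the benzylic C2–O aryl ether bond (key bond, made enantioselectively from a racemic aryl vinyl carbinol and a 2-iodo-6-methoxyphenol) and the C3–C3a bond (5-exo aryl radical closure whose TEMPO trap also delivers the CH2O oxygen).
3. Ring order: dihydrofuran ring 1 (between rings A and B) first; its aldehyde handle becomes the next vinyl carbinol; then dihydrofuran ring 2 (between rings B and C).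
4. All carbon comes from two cheap vanillin-type aldehydes, vinylmagnesium bromide and a stabilised Wittig reagent.

Assumption: the (S)-configured ligand L1 is taken to give the S ether; if a model run shows the opposite sense, its enantiomer is used and nothing else changes.
Abbreviations: OTMP = (2,2,6,6-tetramethylpiperidin-1-yl)oxy; L1 = BINOL-derived phosphoramidite whose nitrogen is part of a 5H-dibenzo[b,f]azepine (P,olefin ligand); ring A = guaiacyl ring, ring B = middle arene, ring C = arene carrying the propenol chain.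

**Route**

Step 1
Reactants: 1 vanillin
Product: 2 4-formyl-2-methoxyphenyl pivalate
Conditions: PivCl, Et3N, DMAP (cat.), CH2Cl2, 0 °C to rt
Reagents that add atoms: pivaloyl chloride, CC(C)(C)C(=O)Cl
Why: DMAP-catalysed O-acylation of the phenol; the pivalate survives the Grignard, Lewis-acid and radical steps, makes ring A less ionisable, and is removed by the final hydride reduction.

Step 2
Reactants: 2 4-formyl-2-methoxyphenyl pivalate
Product: 3 rac-4-(1-hydroxyprop-2-en-1-yl)-2-methoxyphenyl pivalate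
Conditions: CH2=CHMgBr (1.1 equiv), THF, −78 °C; then H2O/NH4Cl
Reagents that add atoms: vinylmagnesium bromide, C=C[Mg]Br
Why: Grignard 1,2-addition to the aldehyde is much faster at −78 °C than attack on the hindered aryl pivalate; the carbinol is made racemic on purpose because step 3 is enantioconvergent.

Step 3
Reactants: 3 rac-4-(1-hydroxyprop-2-en-1-yl)-2-methoxyphenyl pivalate (1.3 equiv); 4 5-iodovanillin
Product: 5 4-[(1S)-1-(4-formyl-2-iodo-6-methoxyphenoxy)prop-2-en-1-yl]-2-methoxyphenyl pivalate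
Conditions: [Ir(cod)Cl]2 (3 mol%), (S)-L1 (12 mol%), Zn(OTf)2 (10 mol%), DCE, 25 °C
Reagents that add atoms: none
Why: Proposed new method: iridium-catalysed enantioconvergent dehydrative O-allylation of a phenol — the Lewis acid and the acidic phenol (pKa near 6.5) activate the hydroxyl of either enantiomer of 3 for ionisation at iridium, both enantiomers funnel into one ligand-bound allyl fragment, and the (P,olefin) ligand directs outer-sphere attack of the phenol oxygen to one face of the aryl-bearing allyl terminus, so the C–O bond and the S centre (future C2 of dihydrofuran ring 1) are made together, while C-allylation is shut off because both ortho positions and the para position of 4 are substituted; closest known reaction type: iridium/(P,olefin)-catalysed direct substitution of racemic branched allylic alcohols by aliphatic alcohols, together with iridium/phosphoramidite allylic etherification of linear carbonates by phenoxides.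

Step 4
Reactants: 5 4-[(1S)-1-(4-formyl-2-iodo-6-methoxyphenoxy)prop-2-en-1-yl]-2-methoxyphenyl pivalate
Product: 7 4-[(2S,3R)-5-formyl-7-methoxy-3-[(OTMP)methyl]-2,3-dihydro-1-benzofuran-2-yl]-2-methoxyphenyl pivalate, via cyclised primary radical 6 (not isolated)
Conditions: Bu3SnH (2 equiv, slow addition), TEMPO (5 equiv), PhMe, 70 °C
Reagents that add atoms: TEMPO, CC1(C)CCCC(C)(C)N1[O]
Why: Oxygenative 5-exo-trig aryl radical cyclisation (tin-mediated, nitroxide trapping): Bu3Sn• removes the iodine, ring closure onto the vinyl group runs through a chair-like transition state with the C2 aryl group pseudo-equatorial (Beckwith–Houk model for a 4-substituted hexenyl radical) to give the 2,3-trans radical 6, and TEMPO couples with it at near-diffusion rate, so C3 (R) is set by relay from the untouched C2 (S).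

Step 5
Reactants: 7 4-[(2S,3R)-5-formyl-7-methoxy-3-[(OTMP)methyl]-2,3-dihydro-1-benzofuran-2-yl]-2-methoxyphenyl pivalate
Product: 8 4-[(2S,3R)-5-(1-hydroxyprop-2-en-1-yl)-7-methoxy-3-[(OTMP)methyl]-2,3-dihydro-1-benzofuran-2-yl]-2-methoxyphenyl pivalate (about 1:1 at the carbinol carbon)
Conditions: CH2=CHMgBr (1.2 equiv), THF, −78 °C; then H2O/NH4Cl
Reagents that add atoms: vinylmagnesium bromide, C=C[Mg]Br
Why: Grignard 1,2-addition to the aldehyde, with pivalate and alkoxyamine inert at −78 °C; the new carbinol centre is left uncontrolled because it is erased on ionisation in step 7.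

Step 6
Reactants: 4 5-iodovanillin
Product: 9 methyl (E)-3-(4-hydroxy-3-iodo-5-methoxyphenyl)prop-2-enoate (methyl 5-iodoferulate)
Conditions: Ph3P=CHCO2Me (1.5 equiv), PhMe, 100 °C
Reagents that add atoms: methyl (triphenylphosphoranylidene)acetate, COC(=O)C=P(c1ccccc1)(c1ccccc1)c1ccccc1
Why: Wittig olefination with a stabilised ylide gives the E enoate, and the free phenol is tolerated when excess ylide is used.

Step 7
Reactants: 8 4-[(2S,3R)-5-(1-hydroxyprop-2-en-1-yl)-7-methoxy-3-[(OTMP)methyl]-2,3-dihydro-1-benzofuran-2-yl]-2-methoxyphenyl pivalate; 9 methyl 5-iodoferulate (1.5 equiv)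
Product: 10 methyl (E)-3-{3-iodo-5-methoxy-4-[(1S)-1-{(2S,3R)-7-methoxy-2-[3-methoxy-4-(pivaloyloxy)phenyl]-3-[(OTMP)methyl]-2,3-dihydro-1-benzofuran-5-yl}prop-2-en-1-yloxy]phenyl}prop-2-enoate
Conditions: [Ir(cod)Cl]2 (4 mol%), (S)-L1 (16 mol%), Zn(OTf)2 (10 mol%), DCE, 0 to 25 °C
Reagents that add atoms: none
Why: Proposed new method: second use of the dehydrative phenol O-allylation of step 3 — both carbinol epimers of 8 ionise at iridium to one allyl fragment, and the ligand rather than the remote stereocentres of dihydrofuran ring 1 fixes the face on which the oxygen of 9 forms the benzylic C–O bond (S, future C2 of dihydrofuran ring 2); closest known reaction type: iridium/(P,olefin)-catalysed enantioconvergent substitution of racemic branched allylic alcohols by O-nucleophiles.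

Step 8
Reactants: 10 the S aryl allyl ether of step 7
Product: 12 methyl (E)-3-[(2S,3R)-7-methoxy-2-{(2S,3R)-7-methoxy-2-[3-methoxy-4-(pivaloyloxy)phenyl]-3-[(OTMP)methyl]-2,3-dihydro-1-benzofuran-5-yl}-3-[(OTMP)methyl]-2,3-dihydro-1-benzofuran-5-yl]prop-2-enoate, via cyclised primary radical 11 (not isolated)
Conditions: Bu3SnH (2 equiv, slow addition), TEMPO (5 equiv), PhMe, 70 °C
Reagents that add atoms: TEMPO, CC1(C)CCCC(C)(C)N1[O]
Why: Same oxygenative 5-exo-trig aryl radical cyclisation as step 4: the ring C aryl radical closes onto the adjacent vinyl group far faster than it can reach the remote enoate, ring B sits pseudo-equatorial so the 2,3-trans radical 11 forms, and TEMPO traps it, setting C3 (R) of dihydrofuran ring 2 by relay from C2 (S).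

Step 9
Reactants: 12 the bis-alkoxyamine enoate of step 8
Product: 13 methyl (E)-3-[(2S,3R)-3-(hydroxymethyl)-2-{(2S,3R)-3-(hydroxymethyl)-7-methoxy-2-[3-methoxy-4-(pivaloyloxy)phenyl]-2,3-dihydro-1-benzofuran-5-yl}-7-methoxy-2,3-dihydro-1-benzofuran-5-yl]prop-2-enoate
Conditions: Zn dust, AcOH/THF/H2O 3:1:1, 60 °C
Reagents that add atoms: none
Why: Reductive N–O cleavage of alkoxyamines by zinc in acetic acid frees both primary alcohols while enoate, pivalate and benzylic aryl ethers stay intact; it is run before the acid-sensitive cinnamyl alcohol and free phenol exist.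

Step 10
Reactants: 13 the diol enoate of step 9
Product: 14 4-[(2S,3R)-3-(hydroxymethyl)-5-{(2S,3R)-3-(hydroxymethyl)-5-[(E)-3-hydroxyprop-1-en-1-yl]-7-methoxy-2,3-dihydro-1-benzofuran-2-yl}-7-methoxy-2,3-dihydro-1-benzofuran-2-yl]-2-methoxyphenol (CNP0250921.2)
Conditions: iBu2AlH (8 equiv), CH2Cl2/THF, −78 to 0 °C; aq. KNaC4H4O6
Reagents that add atoms: none
Why: DIBAL 1,2-reduction of the enoate to the E allylic alcohol with concurrent reductive cleavage of the aryl pivalate (aluminium hydride ester reduction); no stereocentre or ring is touched.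

**Compound list**
1 | vanillin (4-hydroxy-3-methoxybenzaldehyde) | COc1cc(C=O)ccc1O | starting material
2 | 4-formyl-2-methoxyphenyl pivalate | COc1cc(C=O)ccc1OC(=O)C(C)(C)C | intermediate
3 | rac-4-(1-hydroxyprop-2-en-1-yl)-2-methoxyphenyl pivalate | C=CC(O)c1ccc(OC(=O)C(C)(C)C)c(OC)c1 | intermediate
4 | 5-iodovanillin (4-hydroxy-3-iodo-5-methoxybenzaldehyde) | COc1cc(C=O)cc(I)c1O | starting material
5 | 4-[(1S)-1-(4-formyl-2-iodo-6-methoxyphenoxy)prop-2-en-1-yl]-2-methoxyphenyl pivalate | C=C[C@H](Oc1c(I)cc(C=O)cc1OC)c1ccc(OC(=O)C(C)(C)C)c(OC)c1 | intermediate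
6 | cyclised primary radical: 7 with a CH2 radical in place of CH2–OTMP, 2,3-trans, C2 S | COc1cc([C@H]2Oc3c(OC)cc(C=O)cc3[C@@H]2[CH2])ccc1OC(=O)C(C)(C)C | intermediate
7 | 4-[(2S,3R)-5-formyl-7-methoxy-3-[(OTMP)methyl]-2,3-dihydro-1-benzofuran-2-yl]-2-methoxyphenyl pivalate | COc1cc([C@H]2Oc3c(OC)cc(C=O)cc3[C@@H]2CON4C(C)(C)CCCC4(C)C)ccc1OC(=O)C(C)(C)C | intermediate
8 | 4-[(2S,3R)-5-(1-hydroxyprop-2-en-1-yl)-7-methoxy-3-[(OTMP)methyl]-2,3-dihydro-1-benzofuran-2-yl]-2-methoxyphenyl pivalate, both carbinol epimers | COc1cc([C@H]2Oc3c(OC)cc(C(O)C=C)cc3[C@@H]2CON4C(C)(C)CCCC4(C)C)ccc1OC(=O)C(C)(C)C | intermediate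
9 | methyl (E)-3-(4-hydroxy-3-iodo-5-methoxyphenyl)prop-2-enoate | COC(=O)/C=C/c1cc(I)c(O)c(OC)c1 | intermediate
10 | methyl (E)-3-{3-iodo-5-methoxy-4-[(1S)-1-{(2S,3R)-7-methoxy-2-[3-methoxy-4-(pivaloyloxy)phenyl]-3-[(OTMP)methyl]-2,3-dihydro-1-benzofuran-5-yl}prop-2-en-1-yloxy]phenyl}prop-2-enoate | COc1cc([C@H]2Oc3c(OC)cc([C@H](C=C)Oc5c(I)cc(/C=C/C(=O)OC)cc5OC)cc3[C@@H]2CON4C(C)(C)CCCC4(C)C)ccc1OC(=O)C(C)(C)C | intermediate
11 | cyclised primary radical: 12 with a CH2 radical in place of the CH2–OTMP of dihydrofuran ring 2, 2,3-trans | COc1cc([C@H]2Oc3c(OC)cc([C@H]4Oc5c(OC)cc(/C=C/C(=O)OC)cc5[C@@H]4[CH2])cc3[C@@H]2CON6C(C)(C)CCCC6(C)C)ccc1OC(=O)C(C)(C)C | intermediate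
12 | methyl (E)-3-[(2S,3R)-7-methoxy-2-{(2S,3R)-7-methoxy-2-[3-methoxy-4-(pivaloyloxy)phenyl]-3-[(OTMP)methyl]-2,3-dihydro-1-benzofuran-5-yl}-3-[(OTMP)methyl]-2,3-dihydro-1-benzofuran-5-yl]prop-2-enoate | COc1cc([C@H]2Oc3c(OC)cc([C@H]4Oc5c(OC)cc(/C=C/C(=O)OC)cc5[C@@H]4CON6C(C)(C)CCCC6(C)C)cc3[C@@H]2CON7C(C)(C)CCCC7(C)C)ccc1OC(=O)C(C)(C)C | intermediate
13 | methyl (E)-3-[(2S,3R)-3-(hydroxymethyl)-2-{(2S,3R)-3-(hydroxymethyl)-7-methoxy-2-[3-methoxy-4-(pivaloyloxy)phenyl]-2,3-dihydro-1-benzofuran-5-yl}-7-methoxy-2,3-dihydro-1-benzofuran-5-yl]prop-2-enoate | COc1cc([C@H]2Oc3c(OC)cc([C@H]4Oc5c(OC)cc(/C=C/C(=O)OC)cc5[C@@H]4CO)cc3[C@@H]2CO)ccc1OC(=O)C(C)(C)C | intermediate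
14 | 4-[(2S,3R)-3-(hydroxymethyl)-5-{(2S,3R)-3-(hydroxymethyl)-5-[(E)-3-hydroxyprop-1-en-1-yl]-7-methoxy-2,3-dihydro-1-benzofuran-2-yl}-7-methoxy-2,3-dihydro-1-benzofuran-2-yl]-2-methoxyphenol | COc1cc([C@H]2Oc3c(OC)cc([C@H]4Oc5c(OC)cc(/C=C/CO)cc5[C@@H]4CO)cc3[C@@H]2CO)ccc1O | target

**Step count**
Total: 10 steps. Longest linear sequence: 9 steps (1, 2, 3, 4, 5, 7, 8, 9, 10); step 6 is a one-step side branch.

**Three steps most likely to fail**

Step 7 (proposed new C–O coupling on the advanced, electron-rich ring B carbinol). The risks are uncatalysed ionisation giving racemic or linear ether, and re-ionisation of 10. The fallback is known, base-mediated chemistry; it sets out from 8 and comes back at 10. Compound 8 is isomerised with Re2O7 (2 mol%, CH2Cl2, 0 °C; 1,3-transposition driven by conjugation) to the linear alcohol 4-[(2S,3R)-5-[(E)-3-hydroxyprop-1-en-1-yl]-7-methoxy-3-[(OTMP)methyl]-2,3-dihydro-1-benzofuran-2-yl]-2-methoxyphenyl pivalate F4. Methyl chloroformate and pyridine convert it into the methyl carbonate 4-[(2S,3R)-7-methoxy-5-[(E)-3-(methoxycarbonyloxy)prop-1-en-1-yl]-3-[(OTMP)methyl]-2,3-dihydro-1-benzofuran-2-yl]-2-methoxyphenyl pivalate F5. Phenol 9 is deprotonated with NaH to sodium 2-iodo-6-methoxy-4-[(E)-3-methoxy-3-oxoprop-1-en-1-yl]phenolate F6. F5 and F6 are joined with [Ir(cod)Cl]2 and the BINOL-derived phosphoramidite of bis(1-phenylethyl)amine (enantiomer chosen for the S ether) in THF at 25 °C. This is the established branched-selective iridium allylic etherification of linear carbonates by phenoxides, and it gives 10.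

Step 3 (first use of the proposed new method). The risks are a slow reaction with the hindered phenol and erosion of ee through reversible ionisation of the product. The fallback is known chemistry; it sets out from 3 and comes back at 5. Re2O7 (2 mol%, CH2Cl2, 0 °C) transposes 3 to 4-[(E)-3-hydroxyprop-1-en-1-yl]-2-methoxyphenyl pivalate F1. Methyl chloroformate and pyridine give 4-[(E)-3-(methoxycarbonyloxy)prop-1-en-1-yl]-2-methoxyphenyl pivalate F2. Phenol 4 and NaH give sodium 4-formyl-2-iodo-6-methoxyphenolate F3. F2 and F3 are coupled under the same [Ir(cod)Cl]2/phosphoramidite conditions in THF at 25 °C to give 5.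

Step 8 (radical cyclisation with nitroxide capture on the most valuable intermediate; step 4 is its simpler test case). The risks are capture of the aryl radical by TEMPO before ring closure, stannyl radical addition to the enoate, and imperfect trans selectivity. The fallback changes the approach: the oxygen is placed on the acceptor as boron and the chain ends by hydrogen transfer. It sets out from 10 and comes back at 13. Cross-metathesis of 10 with vinylboronic acid pinacol ester, using the second-generation Hoveyda–Grubbs catalyst RuCl2(H2IMes)(=CH-C6H4-2-OiPr) in CH2Cl2 at 40 °C, gives the (E)-alkenyl pinacol boronate of 10 (terminal =CH2 replaced by =CH–Bpin) F7. Reductive 5-exo cyclisation with Bu3SnH and AIBN in PhMe at 80 °C gives the 2,3-trans CH2–Bpin analogue of 12 at dihydrofuran ring 2 (formally 2S,3S because of the boron priority) F8. NaBO3·4H2O in THF/H2O oxidises it to the mono-alcohol in which dihydrofuran ring 2 carries CH2OH and dihydrofuran ring 1 still carries CH2–OTMP F9. The Zn/AcOH conditions of step 9 then give 13.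

**Further compounds**
F1 | step 3 | 4-[(E)-3-hydroxyprop-1-en-1-yl]-2-methoxyphenyl pivalate | COc1cc(/C=C/CO)ccc1OC(=O)C(C)(C)C
F2 | step 3 | 4-[(E)-3-(methoxycarbonyloxy)prop-1-en-1-yl]-2-methoxyphenyl pivalate | COC(=O)OC/C=C/c1ccc(OC(=O)C(C)(C)C)c(OC)c1
F3 | step 3 | sodium 4-formyl-2-iodo-6-methoxyphenolate | COc1cc(C=O)cc(I)c1[O-].[Na+]
F4 | step 7 | 4-[(2S,3R)-5-[(E)-3-hydroxyprop-1-en-1-yl]-7-methoxy-3-[(OTMP)methyl]-2,3-dihydro-1-benzofuran-2-yl]-2-methoxyphenyl pivalate | COc1cc([C@H]2Oc3c(OC)cc(/C=C/CO)cc3[C@@H]2CON4C(C)(C)CCCC4(C)C)ccc1OC(=O)C(C)(C)C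
F5 | step 7 | 4-[(2S,3R)-7-methoxy-5-[(E)-3-(methoxycarbonyloxy)prop-1-en-1-yl]-3-[(OTMP)methyl]-2,3-dihydro-1-benzofuran-2-yl]-2-methoxyphenyl pivalate | COc1cc([C@H]2Oc3c(OC)cc(/C=C/COC(=O)OC)cc3[C@@H]2CON4C(C)(C)CCCC4(C)C)ccc1OC(=O)C(C)(C)C
F6 | step 7 | sodium 2-iodo-6-methoxy-4-[(E)-3-methoxy-3-oxoprop-1-en-1-yl]phenolate | COC(=O)/C=C/c1cc(I)c([O-])c(OC)c1.[Na+]
F7 | step 8 | (E)-alkenyl pinacol boronate of 10 (terminal =CH2 replaced by =CH–Bpin, ether carbon S) | COc1cc([C@H]2Oc3c(OC)cc([C@H](/C=C/B6OC(C)(C)C(C)(C)O6)Oc5c(I)cc(/C=C/C(=O)OC)cc5OC)cc3[C@@H]2CON4C(C)(C)CCCC4(C)C)ccc1OC(=O)C(C)(C)C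
F8 | step 8 | analogue of 12 with CH2–Bpin in place of CH2–OTMP on dihydrofuran ring 2 (2,3-trans) | COc1cc([C@H]2Oc3c(OC)cc([C@H]4Oc5c(OC)cc(/C=C/C(=O)OC)cc5[C@@H]4CB6OC(C)(C)C(C)(C)O6)cc3[C@@H]2CON7C(C)(C)CCCC7(C)C)ccc1OC(=O)C(C)(C)C
F9 | step 8 | analogue of 12 with CH2OH on dihydrofuran ring 2 and CH2–OTMP on dihydrofuran ring 1 | COc1cc([C@H]2Oc3c(OC)cc([C@H]4Oc5c(OC)cc(/C=C/C(=O)OC)cc5[C@@H]4CO)cc3[C@@H]2CON7C(C)(C)CCCC7(C)C)ccc1OC(=O)C(C)(C)C
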